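The numbers in the tables are simulated with made-up constants; scatter was added.

One thing holds between the two earlier runs: at 5.00 d the eta run, at 0.17 M of starting material, shows 35.0% of isomer of the product A, and the epsilon run, at 0.38 M, shows 34.9%. These percentages differ by 0.1 percentage points, so I treat the feed (starting material, other conformer and third conformer together) as first order and take the clock of both runs over to the new flask at 0.25 M.

| flask | starting material | other conformer | protic impurity | remark | time |
|---|---|---|---|---|---|
| eta | 0.17 M | 1 equiv | 0.0125 M | run made earlier |  |
| epsilon | 0.38 M | 1 equiv | 0.0125 M | run made earlier |  |
| flask | 0.25 M | 1.00 equiv | 0.0125 M |  | 15 d |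

- eta (time / d: target / %, isomer of the product A / %): 1.25: 16.3, 11.0; 2.08: 17.6, 19.4; 3.00: 18.3, 26.1; 5.00: 18.6, 35.0; 10.0: 17.0, 44.0; 15.0: 16.7, 46.4
- epsilon (time / d: target / %, isomer of the product A / %): 2.50: 18.9, 22.4; 5.00: 18.9, 34.9; 8.00: 17.5, 42.2; 10.0: 17.7, 45.7; 12.0: 16.2, 46.4; 15.0: 15.8, 48.1

(readings scatter by 0.5 percentage points)

- share of target in target plus isomer of the product A at 40 min
- share of target in target plus isomer of the product A at 15 h
- share of target in target plus isomer of the product A at 15 d
- which of target and isomer of the product A there is more of at 15 d

- percentages count the starting material that a species holds: one side product counts as two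
- steps that have been proposed: starting material <-> other conformer; starting material -> target; other conformer -> isomer of the product A; other conformer <-> third conformer; third conformer -> third product; starting material + target -> side product; starting material + protic impurity -> quenched substrate; target <-> isomer of the product B

I read the rate as the gain of isomer of the product A per window of 5.00 d, averaged over the two runs. The first window gains 35 points, the second 9.9 points and the third 2.4 points, so the rate falls by a factor 3.53 and then 4.12. I assume the rate follows the feed left and take the later factor. That gives, as a reading that carries the scatter of a small third gain, the feed half-life h = 2.45 d, the time in which the unconverted charge halves. The asked 15 d holds 6.13 such half-lives, so I estimate that the accumulated slowing leaves 1.42% of the charge as feed. I therefore take the last readings as near the finish, and I interpolate their shares of target, 26.5% in the eta run and 24.7% in the epsilon run, to 25.8% for the new flask, with isomer of the product A ahead. For 40 min and 15 h the runs hold no reading; the earliest, at 1.25 d in the eta run, has a share of 59.7%, which I take as a floor.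

The forecast gives shares of target of 85% at 40 min, 70% at 15 h and 25.8% at 15 d, with isomer of the product A ahead, and holds that “The target's early burst is probably several times faster”.

The new flask gives shares of target of 73.0% at 40 min, 63.9% at 15 h and 26.1% at 15 d, with 47.6% of isomer of the product A against 16.8% of target.

    starting material ⇌ other conformer (K = 2.90, k = 4.50 × 10⁻⁴ /min)
    starting material → target (k = 3.80 × 10⁻⁴ /min)
    other conformer → isomer of the product A (k = 1.40 × 10⁻⁴ /min)
    other conformer ⇌ third conformer (K = 0.0370, k = 0.0200 /min)
    third conformer → third product (k = 1.60 × 10⁻⁴ /min)
    starting material + target → side product (k = 1.20 × 10⁻⁴ /M/min)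
    starting material + protic impurity → quenched substrate (k = 0.0840 /M/min)
    target ⇌ isomer of the product B (K = 1.70, k = 2.30 × 10⁻⁴ /min)

At 15.0 d this flask holds 1.54% as feed, against my 1.42%. The neighbouring flask takes 4.00 equiv of other conformer, with the other charges and the time held. The same 6.13 half-lives reckon it at the same 1.42%, and that neighbouring flask holds 1.69% as feed. Its target ends at 13.4% and its isomer of the product A at 56.7%, a share of 19.1%.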